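**Retrosynthetic overview**

- The target is a trans lactone A (3R,4R; 5,7-dihydroxy) joined through C3–C3' to a cis lactone B (3'S,4'R; 5',6',7',8'-tetrahydroxy). The last operations are a syn hydrogenation of the C3'=C4' bond of a coumarin B and removal of nine methyl ethers.
- Key disconnection: C3–C3' and C4'–C4a' are made in one radical cascade between the C3 radical of a bromolactone A and an aryl 3-arylpropiolate. Lactone ring A is carried from the starting coumarin, and the pyranone ring of unit B is the only ring formed.
- Feature on which the strategy rests: in benzo ring B every carbon except C4a' bears oxygen (C5', C6', C7', C8', C8a'). The 2,3,4,5-tetramethoxyphenyl ester therefore has a single free carbon ortho to the ester oxygen, and ortho attack or ipso attack with 1,2-acyloxy shift lead to the same 5',6',7',8'-tetramethoxycoumarin.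
- Bromolactone: asymmetric rhodium-catalysed 1,4-arylation of 5,7-dimethoxycoumarin sets C4, then enolate bromination. Alkynoate: lithiation, borylation and oxidation of 1,2,3,4-tetramethoxybenzene, then Steglich esterification.

Key step: step 5

Remark: the SMILES is read as 3R,4R (trans) in lactone A and 3'S,4'R (cis) in lactone B, unprimed locants for the 5,7-dioxygenated unit and primed for the tetraoxygenated unit. (R)-SEGPHOS is assumed to give the 4R adduct, as it does with simpler coumarins.

**Step 1**
Reactants: 1 5,7-dimethoxycoumarin; 2 4-methoxyphenylboronic acid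
Product: 3 (R)-5,7-dimethoxy-4-(4-methoxyphenyl)chroman-2-one
Conditions: Rh(acac)(C2H4)2 (3 mol%), (R)-SEGPHOS (3.3 mol%), 2 (5 equiv, in portions), dioxane/H2O 10:1, 60 °C
Reagents that add atoms: none
Why: Hayashi–Miyaura asymmetric 1,4-addition, in which the aryl–rhodium species (monovalent rhodium) inserts across C3=C4 on the face left open by the bisphosphine and the oxa-π-allyl is protonated by water, setting C4 as R, with excess boronic acid to offset protodeboronation while the 5-methoxy group slows insertion.

**Step 2**
Reactants: 3 (R)-5,7-dimethoxy-4-(4-methoxyphenyl)chroman-2-one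
Product: 5 (3S,4R)-3-bromo-5,7-dimethoxy-4-(4-methoxyphenyl)chroman-2-one, via lithium enolate 4 (not isolated)
Conditions: LiN(SiMe3)2 (1.1 equiv), THF, -78 °C; enolate added to BrCl2C–CCl2Br (1.3 equiv), THF, -78 °C; AcOH quench
Reagents that add atoms: 1,2-dibromo-1,1,2,2-tetrachloroethane, BrC(Cl)(Cl)C(Cl)(Cl)Br (bromine of 5); lithium bis(trimethylsilyl)amide, [Li]N([Si](C)(C)C)[Si](C)(C)C (lithium of 4 only)
Why: Electrophilic α-bromination of a lactone enolate by halophilic attack on a polyhalide that leaves the bromination-prone ring A (free C6 and C8) alone; bromine should enter anti to the C4 aryl group to give the trans bromide, in which H4 and Br are cis so that anti elimination of HBr is not open, and the C3 centre is made planar again in step 5.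

**Step 3**
Reactants: 6 1,2,3,4-tetramethoxybenzene
Product: 9 2,3,4,5-tetramethoxyphenol, via aryllithium 7 (not isolated), via lithium aryltrimethoxyborate 8 (not isolated)
Conditions: n-BuLi, TMEDA, THF, 0 °C; B(OMe)3, -78 °C to rt; AcOH, 30% H2O2, 0 °C to rt
Reagents that add atoms: hydrogen peroxide, OO (hydroxyl oxygen of 9); n-butyllithium, [Li]CCCC (lithium of 7 and 8 only); trimethyl borate, COB(OC)OC (boron and methoxy groups of 8 only)
Why: Directed ortho-lithiation beside a methoxy group (C5 and C6 are equivalent), borylation to the ate complex and oxidative 1,2-shift of the aryl group from boron to oxygen place the hydroxyl on a carbon whose one ortho neighbour is unsubstituted.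

**Step 4**
Reactants: 9 2,3,4,5-tetramethoxyphenol; 10 3-(4-methoxyphenyl)propiolic acid
Product: 11 2,3,4,5-tetramethoxyphenyl 3-(4-methoxyphenyl)propiolate
Conditions: DCC (1.2 equiv), DMAP (10 mol%), CH2Cl2, 0 °C to rt
Reagents that add atoms: none
Why: Steglich esterification, in which DMAP relays the O-acylisourea to the phenol under neutral conditions that leave the alkyne untouched.

**Step 5**
Reactants: 5 (3S,4R)-3-bromo-5,7-dimethoxy-4-(4-methoxyphenyl)chroman-2-one; 11 2,3,4,5-tetramethoxyphenyl 3-(4-methoxyphenyl)propiolate
Product: 12 (3R,4R)-5,7-dimethoxy-4-(4-methoxyphenyl)-3-[5,6,7,8-tetramethoxy-4-(4-methoxyphenyl)-2-oxo-2H-chromen-3-yl]chroman-2-one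
Conditions: fac-Ir(ppy)3 (2 mol%), 2,6-lutidine (2 equiv), 11 (2.5 equiv), dry degassed MeCN (0.3 M in 5), blue LEDs (450 nm), rt, Ar
Reagents that add atoms: none
Why: Excited fac-Ir(ppy)3 transfers one electron to the C3–Br bond of 5; bromide leaves and the planar C3 radical, electrophilic because it is α to the lactone carbonyl, adds to the alkyne carbon of 11 next to the ester carbonyl, so that the vinyl radical sits on C4' beside the 4-methoxyphenyl group. The closest known reaction type is the visible-light radical addition and cyclisation of aryl 3-arylpropiolates with α-bromo carbonyl compounds to 3-alkyl-4-arylcoumarins. The pyranone ring of coumarin B closes when the C4' vinyl radical attacks ring B, either directly at the one unsubstituted carbon ortho to the ester oxygen (six-membered closure) or 5-exo at the ipso carbon followed by a 1,2-acyloxy shift to that same carbon; since the four other ring carbons all carry methoxy, both paths give the 5',6',7',8'-tetramethoxy pattern, and oxidation of the cyclohexadienyl radical by tetravalent iridium with loss of a proton to 2,6-lutidine restores the arene and the trivalent catalyst. C3 is the only new stereocentre and is controlled by the 4-methoxyphenyl group on C4, which covers one face of the radical so that the alkyne bonds trans to it; this is also the more stable epimer, so cis material could be equilibrated with DBU. The step needs the bimolecular addition to outrun reduction of the radical, a 1,2-aryl shift and loss of HBr, which the excess of 11, the high concentration and the trans bromide favour, and it needs the spiro radical from ipso attack to rearrange and not be oxidised to a spirodienone, which the low stationary concentration of tetravalent iridium and dry conditions favour.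

**Step 6**
Reactants: 12 (3R,4R)-5,7-dimethoxy-4-(4-methoxyphenyl)-3-[5,6,7,8-tetramethoxy-4-(4-methoxyphenyl)-2-oxo-2H-chromen-3-yl]chroman-2-one
Product: 13 (3R,4R)-5,7-dimethoxy-4-(4-methoxyphenyl)-3-[(3S,4R)-5,6,7,8-tetramethoxy-4-(4-methoxyphenyl)-2-oxochroman-3-yl]chroman-2-one
Conditions: H2 (60 bar), 20% Pd(OH)2/C, EtOAc/AcOH 4:1, 50 °C
Reagents that add atoms: none
Why: Heterogeneous syn hydrogenation of the tetrasubstituted C3'=C4' bond delivers both hydrogens to one face, which makes H3' and H4' cis; allylic 1,3-strain against the C4' aryl group should hold C3–H in the coumarin plane, so that carbonyl carbon C2 of lactone A lies over one face and the diarylmethyl carbon C4 under the other, and adsorption on the C2 face gives 3'S,4'R.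

**Step 7**
Reactants: 13 (3R,4R)-5,7-dimethoxy-4-(4-methoxyphenyl)-3-[(3S,4R)-5,6,7,8-tetramethoxy-4-(4-methoxyphenyl)-2-oxochroman-3-yl]chroman-2-one
Product: 14 (3R,4R)-5,7-dihydroxy-4-(4-hydroxyphenyl)-3-[(3S,4R)-5,6,7,8-tetrahydroxy-4-(4-hydroxyphenyl)-2-oxochroman-3-yl]chroman-2-one (CNP0064734.4)
Conditions: BBr3 (20 equiv), CH2Cl2, -78 °C to rt, Ar; degassed ice-cold aq. Na2S2O4 work-up
Reagents that add atoms: none
Why: Lewis-acid ether cleavage, in which each ArO(Me)–BBr3 adduct loses bromomethane by SN2 attack of bromide on the methyl group and the aryl borates are hydrolysed on work-up, while the two aryl lactones and the four stereocentres, never exposed to base, should persist and the oxygen-free reducing work-up protects the tetrahydroxy ring B from oxidation to quinones.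

**Compound list**

1 | 5,7-dimethoxycoumarin | COc1cc(OC)c2ccc(=O)oc2c1 | starting material
2 | 4-methoxyphenylboronic acid | COc1ccc(B(O)O)cc1 | starting material
3 | (R)-5,7-dimethoxy-4-(4-methoxyphenyl)chroman-2-one | O=C1Oc2cc(OC)cc(OC)c2[C@@H](c2ccc(OC)cc2)C1 | intermediate
4 | lithium enolate of 3 (lithium (R)-5,7-dimethoxy-4-(4-methoxyphenyl)-4H-chromen-2-olate) | [Li]OC1=C[C@H](c2ccc(OC)cc2)c2c(OC)cc(OC)cc2O1 | intermediate (not isolated)
5 | (3S,4R)-3-bromo-5,7-dimethoxy-4-(4-methoxyphenyl)chroman-2-one (trans) | O=C1Oc2cc(OC)cc(OC)c2[C@@H](c2ccc(OC)cc2)[C@@H]1Br | intermediate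
6 | 1,2,3,4-tetramethoxybenzene | COc1ccc(OC)c(OC)c1OC | starting material
7 | 2,3,4,5-tetramethoxyphenyllithium | [Li]c1cc(OC)c(OC)c(OC)c1OC | intermediate (not isolated)
8 | lithium trimethoxy(2,3,4,5-tetramethoxyphenyl)borate | [Li+].CO[B-](OC)(OC)c1cc(OC)c(OC)c(OC)c1OC | intermediate (not isolated)
9 | 2,3,4,5-tetramethoxyphenol | Oc1cc(OC)c(OC)c(OC)c1OC | intermediate
10 | 3-(4-methoxyphenyl)propiolic acid | COc1ccc(cc1)C#CC(=O)O | starting material
11 | 2,3,4,5-tetramethoxyphenyl 3-(4-methoxyphenyl)propiolate | COc1ccc(cc1)C#CC(=O)Oc1cc(OC)c(OC)c(OC)c1OC | intermediate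
12 | (3R,4R)-5,7-dimethoxy-4-(4-methoxyphenyl)-3-[5,6,7,8-tetramethoxy-4-(4-methoxyphenyl)-2-oxo-2H-chromen-3-yl]chroman-2-one | O=C1Oc2cc(OC)cc(OC)c2[C@@H](c2ccc(OC)cc2)[C@@H]1C1=C(c2ccc(OC)cc2)c2c(OC)c(OC)c(OC)c(OC)c2OC1=O | intermediate
13 | (3R,4R)-5,7-dimethoxy-4-(4-methoxyphenyl)-3-[(3S,4R)-5,6,7,8-tetramethoxy-4-(4-methoxyphenyl)-2-oxochroman-3-yl]chroman-2-one | O=C1Oc2cc(OC)cc(OC)c2[C@@H](c2ccc(OC)cc2)[C@@H]1[C@H]1C(=O)Oc2c(OC)c(OC)c(OC)c(OC)c2[C@H]1c1ccc(OC)cc1 | intermediate
14 | (3R,4R)-5,7-dihydroxy-4-(4-hydroxyphenyl)-3-[(3S,4R)-5,6,7,8-tetrahydroxy-4-(4-hydroxyphenyl)-2-oxochroman-3-yl]chroman-2-one | O=C1Oc2cc(O)cc(O)c2[C@@H](c2ccc(O)cc2)[C@@H]1[C@H]1C(=O)Oc2c(O)c(O)c(O)c(O)c2[C@H]1c1ccc(O)cc1 | target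

**Step count**

Total: 7 steps. Longest linear sequence: 5 steps (steps 1, 2, 5, 6, 7; the branch through steps 3 and 4 is equally long).

**Steps most likely to fail**

Step 5. The hindered secondary C3 radical may add to the internal alkyne too slowly, so that its reduction, a 1,2-aryl shift, loss of HBr from the bromide, or oxidative capture of the spiro radical takes over. The fallback builds coumarin B by polar chemistry, an intramolecular aldol condensation, instead of the radical cascade. It sets out from 3 (through enolate 4) and from 9, and comes back at 12.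
- Enolate 4 is alkylated with tert-butyl bromoacetate (THF, -78 °C) anti to the C4 aryl group, which should give tert-butyl 2-[(3S,4R)-5,7-dimethoxy-4-(4-methoxyphenyl)-2-oxochroman-3-yl]acetate F1.
- CF3CO2H in CH2Cl2 should then give 2-[(3S,4R)-5,7-dimethoxy-4-(4-methoxyphenyl)-2-oxochroman-3-yl]acetic acid F2.
- Phenol 9 is acylated at its one free ring carbon with 4-methoxybenzoyl chloride and TiCl4 (CH2Cl2, 0 °C to rt) to give (2-hydroxy-3,4,5,6-tetramethoxyphenyl)(4-methoxyphenyl)methanone F3.
- Esterification of F2 with F3 (DCC, DMAP, CH2Cl2) should give 2-(4-methoxybenzoyl)-3,4,5,6-tetramethoxyphenyl 2-[(3S,4R)-5,7-dimethoxy-4-(4-methoxyphenyl)-2-oxochroman-3-yl]acetate F4.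
- DBU in MeCN at 60 °C closes the pyranone ring by condensation of the ester CH2 with the diaryl ketone and loss of water. If C3 epimerises under the base it should settle in the trans configuration of 12.

Step 6. The shielded tetrasubstituted double bond may not reach the metal surface, or hydrogen may be delivered to the wrong face if the conformation about C3–C3' differs from the one assumed. The fallback is an electron-transfer conjugate reduction, which does not depend on adsorption. It sets out from 12 and comes back at 13. SmI2 with t-BuOH and N,N-dimethylacetamide in THF at 0 °C should reduce only the unsaturated lactone B. C4' is protonated first, and the samarium enolate is then protonated at C3' from the face away from the C4' aryl group, which should again give the cis lactone. It makes no new compound (entry F0).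

Step 1. Insertion of the aryl–rhodium species into the electron-rich, peri-hindered C3=C4 bond may be slower than protodeboronation of 2. The fallback separates the arylation from the creation of the stereocentre. It sets out from 1 and 2 and comes back at 3. An oxidative Heck reaction (Pd(OAc)2, 1,10-phenanthroline, O2, DMF, 80 °C) should give 5,7-dimethoxy-4-(4-methoxyphenyl)-2H-chromen-2-one F5. An enantioselective copper hydride conjugate reduction (Cu(OAc)2, the enantiomer of DTBM-SEGPHOS that gives 4R, diethoxymethylsilane, t-BuOH, toluene, rt) should then give 3.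

**Further compounds**

F1 | step 5 | tert-butyl 2-[(3S,4R)-5,7-dimethoxy-4-(4-methoxyphenyl)-2-oxochroman-3-yl]acetate | O=C1Oc2cc(OC)cc(OC)c2[C@@H](c2ccc(OC)cc2)[C@@H]1CC(=O)OC(C)(C)C
F2 | step 5 | 2-[(3S,4R)-5,7-dimethoxy-4-(4-methoxyphenyl)-2-oxochroman-3-yl]acetic acid | O=C1Oc2cc(OC)cc(OC)c2[C@@H](c2ccc(OC)cc2)[C@@H]1CC(=O)O
F3 | step 5 | (2-hydroxy-3,4,5,6-tetramethoxyphenyl)(4-methoxyphenyl)methanone | COc1ccc(cc1)C(=O)c1c(O)c(OC)c(OC)c(OC)c1OC
F4 | step 5 | 2-(4-methoxybenzoyl)-3,4,5,6-tetramethoxyphenyl 2-[(3S,4R)-5,7-dimethoxy-4-(4-methoxyphenyl)-2-oxochroman-3-yl]acetate | O=C1Oc2cc(OC)cc(OC)c2[C@@H](c2ccc(OC)cc2)[C@@H]1CC(=O)Oc1c(OC)c(OC)c(OC)c(OC)c1C(=O)c1ccc(OC)cc1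
F0 | step 6 | none | none
F5 | step 1 | 5,7-dimethoxy-4-(4-methoxyphenyl)-2H-chromen-2-one | O=C1C=C(c2ccc(OC)cc2)c2c(OC)cc(OC)cc2O1
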